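**Retrosynthetic overview**
- The only ring to be made is the 4-pyranone. It is opened at the aryl C–O bond (O1–C8a), giving an open 1,3-diketone that still carries a methoxy group at the carbon that becomes C8a.
- Forward, the enol oxygen displaces that methoxy group (loss of MeOH) in a proposed photoredox cation-radical SNAr ring closure.
- The 1,3-diketone comes from a crossed Claisen condensation of 2,3,5,6-tetramethoxyacetophenone with methyl 2,5-dimethoxybenzoate.
- The acetophenone comes from ortho-lithiation of symmetrical 1,2,4,5-tetramethoxybenzene and acylation with a Weinreb amide.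
- Ring order: both benzene rings are bought; the pyranone ring is formed last.

Assumption: the target has no stereocentre or other stereogenic element, so it is made as the single achiral compound; the three starting materials are taken as catalogue chemicals.

**Step 1**
Reactants: 1 1,2,4,5-tetramethoxybenzene; 2 N-methoxy-N-methylacetamide
Product: 5 1-(2,3,5,6-tetramethoxyphenyl)ethan-1-one, via aryllithium 3 (not isolated), via lithium aminal alkoxide 4 (not isolated)
Conditions: n-BuLi (1.1 equiv), THF, 0 °C, 1 h; then 2 (1.2 equiv), −78 → 0 °C; 1 M HCl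
Reagents that add atoms: n-butyllithium, [Li]CCCC (supplies the lithium of 3 and 4; no atom of it remains in 5)
Why: Directed ortho-metalation followed by Weinreb ketone synthesis: the only ring C–H type of 1 lies between two methoxy groups and lithiates cleanly, the N,O-chelated adduct 4 stops over-addition, and acid work-up releases the ketone with all four methyl ethers intact (the racemic centre of 4 disappears on collapse; 5 has no stereocentre).

**Step 2**
Reactants: 5 1-(2,3,5,6-tetramethoxyphenyl)ethan-1-one; 6 methyl 2,5-dimethoxybenzoate
Product: 8 1-(2,5-dimethoxyphenyl)-3-(2,3,5,6-tetramethoxyphenyl)propane-1,3-dione, via sodium diketonate 7 (not isolated)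
Conditions: NaH (2.5 equiv), 6 (1.2 equiv), THF, 65 °C, 5 h; then 1 M HCl, 0 °C
Reagents that add atoms: sodium hydride, [Na+].[H-] (supplies the sodium of 7; no atom of it remains in 8)
Why: Crossed Claisen condensation: only 5 is enolisable, its di-ortho-substituted carbonyl does not self-condense, ester 6 cannot enolise, and irreversible deprotonation of the product to diketonate 7 drives the acylation (no stereocentre).

**Step 3**
Reactants: 8 1-(2,5-dimethoxyphenyl)-3-(2,3,5,6-tetramethoxyphenyl)propane-1,3-dione
Product: 9 2-(2,5-dimethoxyphenyl)-5,6,8-trimethoxy-4H-chromen-4-one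
Conditions: 3,6-di-tert-butyl-9-mesityl-10-phenylacridinium BF4 (5 mol%), DCE/CF3CH2OH 1:1 (0.05 M), 455 nm LEDs, N2, 25 °C, 24 h
Reagents that add atoms: none
Why: Proposed new method: an intramolecular enol-oxygen cation-radical-accelerated SNAr, in which the excited acridinium (E* est. +2.1 V vs SCE) oxidises the more electron-rich tetramethoxyaryl ring (est. +1.1 V, against at least +1.5 V for the dimethoxyaryl ring) to its radical cation, whose charge sits on the para-related methoxy-bearing carbons; the enol oxygen of the diketone then adds ipso at the ortho C–OMe carbon through a six-membered transition state, trifluoroethanol-assisted loss of methanol gives the chromone radical cation, and this is reduced by the acridine radical or by a further molecule of 8 in a chain, so the closure is redox-neutral and needs no prior demethylation; the closest known reaction types are the intermolecular cation-radical-accelerated SNAr of alkoxyarenes with azole and amine nucleophiles under acridinium photoredox catalysis and the anodic ipso-substitution of p-dimethoxyarenes, and no stereocentre is formed.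

**Compound list**
1 | 1,2,4,5-tetramethoxybenzene | COc1cc(OC)c(OC)cc1OC | starting material
2 | N-methoxy-N-methylacetamide | CC(=O)N(C)OC | starting material
3 | (2,3,5,6-tetramethoxyphenyl)lithium | [Li]c1c(OC)c(OC)cc(OC)c1OC | intermediate
4 | lithium 1-[methoxy(methyl)amino]-1-(2,3,5,6-tetramethoxyphenyl)ethan-1-olate (racemic) | [Li+].CC([O-])(N(C)OC)c1c(OC)c(OC)cc(OC)c1OC | intermediate
5 | 1-(2,3,5,6-tetramethoxyphenyl)ethan-1-one | CC(=O)c1c(OC)c(OC)cc(OC)c1OC | intermediate
6 | methyl 2,5-dimethoxybenzoate | COC(=O)c1cc(OC)ccc1OC | starting material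
7 | sodium (Z)-1-(2,5-dimethoxyphenyl)-3-oxo-3-(2,3,5,6-tetramethoxyphenyl)prop-1-en-1-olate | [Na+].[O-]/C(=C\C(=O)c1c(OC)c(OC)cc(OC)c1OC)c1cc(OC)ccc1OC | intermediate
8 | 1-(2,5-dimethoxyphenyl)-3-(2,3,5,6-tetramethoxyphenyl)propane-1,3-dione (drawn as the diketo form; mainly the chelated enol) | COc1ccc(OC)c(C(=O)CC(=O)c2c(OC)c(OC)cc(OC)c2OC)c1 | intermediate
9 | 2-(2,5-dimethoxyphenyl)-5,6,8-trimethoxy-4H-chromen-4-one (achiral) | COc1ccc(OC)c(-c2cc(=O)c3c(OC)c(OC)cc(OC)c3o2)c1 | target

**Step count**
Total step count: 3. Longest linear sequence: 3 steps (1 → 5 → 8 → 9).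

**Steps most likely to fail, most risky first**

Step 3 (the proposed new ring closure). The radical cation of so electron-rich a ring may be too stabilised to be trapped, back electron transfer may dominate, or some closure may occur onto the 2-methoxy carbon of the other ring to give the regioisomeric chromone. The fallback uses known chemistry, sets out from 5 and comes back to the route at 9. Claisen–Schmidt condensation of 5 with 2,5-dimethoxybenzaldehyde (COc1ccc(OC)c(C=O)c1; KOH, EtOH, rt) gives (E)-3-(2,5-dimethoxyphenyl)-1-(2,3,5,6-tetramethoxyphenyl)prop-2-en-1-one F1. BCl3 (1.1 equiv, CH2Cl2, −78 → 0 °C) then removes one of the two equivalent, carbonyl-chelated ortho methyl groups to give (E)-3-(2,5-dimethoxyphenyl)-1-(2-hydroxy-3,5,6-trimethoxyphenyl)prop-2-en-1-one F2. Oxidative cyclisation of F2 with I2 (10 mol%) in DMSO at 120 °C gives 9. In this sequence the regiochemistry of ring closure is unambiguous, because only the A-ring phenol is free.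

Step 1. The hindered, basic aryllithium may enolise the acetamide instead of adding, returning 1. The fallback replaces metalation by electrophilic substitution, sets out from 1 and comes back at 5. Friedel–Crafts acetylation of 1 (AcCl, AlCl3 2.5 equiv, CH2Cl2, 0 °C → rt) proceeds with chelation-driven loss of one ortho methyl group to give 1-(2-hydroxy-3,5,6-trimethoxyphenyl)ethan-1-one F3. Re-methylation of F3 (Me2SO4, K2CO3, acetone, reflux) gives 5; any 5 formed directly in the acylation joins the same material.

Step 2. The Claisen condensation may stall or revert (retro-Claisen on work-up). The fallback replaces acyl substitution by aldol addition and oxidation, sets out from 5 and comes back at 8. The lithium enolate of 5 (LDA, THF, −78 °C) is added to 2,5-dimethoxybenzaldehyde to give racemic 3-(2,5-dimethoxyphenyl)-3-hydroxy-1-(2,3,5,6-tetramethoxyphenyl)propan-1-one F4. Oxidation of F4 with Dess–Martin periodinane (CH2Cl2, rt) gives 8.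

**Further compounds**
F1 | step 3 | (E)-3-(2,5-dimethoxyphenyl)-1-(2,3,5,6-tetramethoxyphenyl)prop-2-en-1-one | COc1ccc(OC)c(/C=C/C(=O)c2c(OC)c(OC)cc(OC)c2OC)c1
F2 | step 3 | (E)-3-(2,5-dimethoxyphenyl)-1-(2-hydroxy-3,5,6-trimethoxyphenyl)prop-2-en-1-one | COc1ccc(OC)c(/C=C/C(=O)c2c(O)c(OC)cc(OC)c2OC)c1
F3 | step 1 | 1-(2-hydroxy-3,5,6-trimethoxyphenyl)ethan-1-one | CC(=O)c1c(O)c(OC)cc(OC)c1OC
F4 | step 2 | 3-(2,5-dimethoxyphenyl)-3-hydroxy-1-(2,3,5,6-tetramethoxyphenyl)propan-1-one (racemic) | COc1ccc(OC)c(C(O)CC(=O)c2c(OC)c(OC)cc(OC)c2OC)c1
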